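The data were computed with made-up constants.

If every Xa that goes has to take one Xb with it, the cedar run can lose at most 36.7% of its Xa, a figure I call the Xb allowance, the Xb charged as a fraction of the Xa charged. On that premise Xb is the limiting reagent, charged in a smaller amount than Xa, and Xa stands at 63.3% or higher at 90 s.

| flask | Xa | Xb | Xp | time |
|---|---|---|---|---|
| maple | 0.600 M | 0.660 M |  |  |
| larch | 0.360 M | 0.420 M |  |  |
| birch | 0.600 M | 0.660 M | 0.180 M |  |
| oak | 0.300 M | 0.660 M |  |  |
| cedar | 0.600 M | 0.220 M |  | 90 s |

- maple run (time / s: [Xa] / M): 3.6: 0.547; 8.0: 0.484; 18: 0.377; 40: 0.225; 90: 0.076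
- larch run (time / s: [Xa] / M): 3.6: 0.339; 8.0: 0.293; 18: 0.249; 40: 0.147; 90: 0.070
- birch run (time / s: [Xa] / M): 3.6: 0.534; 8.0: 0.471; 18: 0.371; 40: 0.227; 90: 0.085
- oak run (time / s: [Xa] / M): 3.6: 0.281; 8.0: 0.249; 18: 0.198; 40: 0.122; 90: 0.041

(readings scatter by 0.005 M)

- Overall: Xa + Xb -> Xp.
- Constant volume, constant temperature.
- "The second partner" is Xb.
- An order is taken over about fifteen percent of the charge, up and down.

1. apparent order in [Xb] of the starting rate, round the charge of the maple run (the rate where two percent of its Xa have turned into Xp)
2. apparent order in [Xa] of the starting rate, round the charge of the maple run (the rate where two percent of its Xa have turned into Xp) (one fixed amount of Xp, the same in the runs compared)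
3. Xa in the cedar run at 90 s, as a share of the Xa charged

You should know that the earlier runs don't test that premise directly: by its last reading the maple run has lost 87.3% of its Xa, less than its allowance of 110%. They do speak against it, though. On the premise, the oak run holds 2.95 times as much Xb as the maple run at the last reading, yet the two keep much the same share of their Xa there, 13.7% and 12.7%. So I don't trust the floor. My own estimate for the cedar run is taken from the larch run, which keeps 19.4% of its Xa at 90 s and is charged with less Xb than the maple run.

Your forecast is different: order 0.08 in Xb, order 1.08 in Xa, and 64% for the cedar run, since “Xa then stalls near 0.38–0.385 M, about 64%”. On the orders I offer nothing of my own.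

The flask gives order 1.1 in Xb, order 1.1 in Xa, and in the cedar run at 90 s 18.4% of the Xa charged.

    Xa + Xb → Xp (0.01070 L mol⁻¹ s⁻¹)
    Xp + Xb → Xq (0.004030 L mol⁻¹ s⁻¹)
    Xa → Z (0.01270 s⁻¹)
    2 Xa → L (0.007470 L mol⁻¹ s⁻¹)

The cedar run has lost 81.6% of its Xa against an allowance of 36.7%, so at least 45 percentage points of the charge left by steps that take no Xb. One such step is the conversion of Xa into Z: the cedar run without that step keeps 48.6% of its Xa, not 18.4%. Even that flask has lost 51.4%, more than the allowance by 15 points.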